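The side chain is cut between C11 (numbered from the naphthoquinone ring), the methyl-bearing sp3 stereocentre of the third isoprene unit, and C12, the methylene homoallylic to the C14=C15 double bond. Because C12 is not allylic, the hexaene half forms a well-behaved primary Grignard reagent; because C11 carries only H, CH3 and two chains, its configuration can be bought as (R)-propylene oxide and inverted. The key step is a copper-catalysed SN2 cross-coupling of this Grignard reagent with a secondary tosylate on the half that already holds the naphthoquinone, masked as its 1,4-dimethoxynaphthalene; it joins both halves and sets C11 in one operation.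

Key step: step 15

Assumption: 1,4-dimethoxy-2-methylnaphthalene, (S)-citronellyl bromide, (R)-propylene oxide and (2E,6E)-farnesyl bromide are taken as catalogue compounds; side-chain locants in the Why lines count outwards from the ring carbon.

Step 1
Reactants: 1 (S)-citronellyl bromide [(6S)-8-bromo-2,6-dimethyloct-2-ene]; 2 (R)-propylene oxide [(R)-2-methyloxirane]
Product: 4 (2R,6R)-6,10-dimethylundec-9-en-2-ol, via (S)-citronellylmagnesium bromide 3 (not isolated)
Conditions: Mg, THF, 40 °C; then CuI (10 mol %), 2, THF, −30 → 0 °C; aq. NH4Cl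
Reagents that add atoms: none
Why: Copper-catalysed Grignard opening of a terminal epoxide at its CH2 carbon touches neither stereocentre, so C6 comes from the citronellyl unit and the carbinol centre from (R)-propylene oxide.

Step 2
Reactants: 4 (2R,6R)-6,10-dimethylundec-9-en-2-ol
Product: 5 (4R,8R)-4-methylnonane-1,8-diol
Conditions: O3, CH2Cl2/MeOH, −78 °C; then NaBH4, −78 °C → rt
Reagents that add atoms: ozone, [O-][O+]=O
Why: Ozonolysis of the only C=C with reductive work-up should turn the prenyl terminus into a primary alcohol, the isopropylidene carbon leaving as propan-2-ol.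

Step 3
Reactants: 5 (4R,8R)-4-methylnonane-1,8-diol
Product: 6 (2R,6R)-9-iodo-6-methylnonan-2-ol
Conditions: I2 (1.05 equiv), PPh3, imidazole, CH2Cl2, 0 °C
Reagents that add atoms: iodine, II
Why: Appel-type iodination (Garegg–Samuelsson conditions) is much faster at the unhindered primary hydroxyl than at the secondary one, which should stay free.

Step 4
Reactants: 6 (2R,6R)-9-iodo-6-methylnonan-2-ol
Product: 7 (2R,6S)-6-methylundec-10-yn-2-ol
Conditions: lithium acetylide–ethylenediamine complex (3 equiv), DMSO, 15 °C → rt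
Reagents that add atoms: lithium acetylide, [Li]C#C
Why: SN2 alkynylation of a primary iodide, the secondary hydroxyl being only deprotonated by the excess acetylide and returned on work-up (the C6 descriptor changes from R to S through the priority rules alone).

Step 5
Reactants: 8 1,4-dimethoxy-2-methylnaphthalene
Product: 9 2-(chloromethyl)-1,4-dimethoxy-3-methylnaphthalene
Conditions: paraformaldehyde, conc. HCl, AcOH, rt
Reagents that add atoms: formaldehyde, C=O; hydrogen chloride, Cl
Why: Blanc chloromethylation should go to C3, the only free position of the electron-rich ring that carries the two methoxy groups.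

Step 6
Reactants: 7 (2R,6S)-6-methylundec-10-yn-2-ol; 9 2-(chloromethyl)-1,4-dimethoxy-3-methylnaphthalene
Product: 11 (2R,6S,10E)-12-(1,4-dimethoxy-3-methylnaphthalen-2-yl)-6,10-dimethyldodec-10-en-2-ol, via alkenylalane 10 (not isolated)
Conditions: Me3Al (3 equiv), Cp2ZrCl2 (0.25 equiv), CH2Cl2, 0 °C → rt; volatiles off, THF; then 9, NiCl2(PPh3)2 (5 mol %) pre-reduced with n-BuLi (10 mol %) to zerovalent nickel, THF, rt; aq. Rochelle salt
Reagents that add atoms: trimethylaluminium, C[Al](C)C
Why: Negishi zirconium-catalysed syn-carboalumination of the terminal alkyne (hydroxyl carried as its dimethylaluminium alkoxide) should give only the (E)-2-methylalkenylalane, and nickel-catalysed cross-coupling with the benzylic chloride retains that geometry, which fixes the 10E trisubstituted double bond.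

Step 7
Reactants: 11 (2R,6S,10E)-12-(1,4-dimethoxy-3-methylnaphthalen-2-yl)-6,10-dimethyldodec-10-en-2-ol
Product: 12 (2R,6S,10E)-12-(1,4-dimethoxy-3-methylnaphthalen-2-yl)-6,10-dimethyldodec-10-en-2-yl 4-methylbenzenesulfonate
Conditions: TsCl, pyridine, DMAP (cat.), CH2Cl2, 0 °C → rt
Reagents that add atoms: p-toluenesulfonyl chloride, Cc1ccc(cc1)S(=O)(=O)Cl
Why: O-sulfonylation leaves the C–O bond and hence the 2R configuration untouched.

Step 8
Reactants: 13 (2E,6E)-farnesyl bromide [(2E,6E)-1-bromo-3,7,11-trimethyldodeca-2,6,10-triene]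
Product: 14 (2E,6E)-farnesyl phenyl sulfone
Conditions: PhSO2Na, DMF, rt
Reagents that add atoms: sodium benzenesulfinate, [Na+].[O-]S(=O)c1ccccc1
Why: SN2 S-alkylation of the sulfinate by the primary allylic bromide should keep the 2E geometry.

Step 9
Reactants: 13 (2E,6E)-farnesyl bromide
Product: 16 (3E,7E)-4,8,12-trimethyltrideca-3,7,11-trien-1-ol (homofarnesol), via homofarnesyl silane 15 (not isolated)
Conditions: i-PrOMe2SiCH2MgCl (1.5 equiv, from the chloromethylsilane and Mg), CuI (10 mol %), THF, 0 °C; aq. NH4Cl wash; then, on the organic phase without isolation, KF, KHCO3, 30% H2O2, THF/MeOH, rt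
Reagents that add atoms: (isopropoxydimethylsilyl)methylmagnesium chloride, CC(C)O[Si](C)(C)C[Mg]Cl; hydrogen peroxide, OO
Why: The silylmethyl Grignard reagent, a hydroxymethyl-anion equivalent, should couple at the primary allylic carbon under copper catalysis (attack at the other allyl terminus would have to build a quaternary centre), and Tamao oxidation of the C–Si bond then gives the homoallylic alcohol without touching the alkenes.

Step 10
Reactants: 16 (3E,7E)-4,8,12-trimethyltrideca-3,7,11-trien-1-ol
Product: 17 (2E,6E,10E)-2,6,10-trimethyltrideca-2,6,10-triene-1,13-diol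
Conditions: SeO2 (0.2 equiv), t-BuOOH (3 equiv), salicylic acid (0.1 equiv), CH2Cl2, 0 °C → rt
Reagents that add atoms: tert-butyl hydroperoxide, CC(C)(C)OO (terminal oxidant; the oxygen is passed on by catalytic selenium dioxide, O=[Se]=O)
Why: Riley allylic oxidation (ene reaction, then [2,3]-sigmatropic shift) should attack the terminal gem-dimethyl alkene at its (E)-methyl group and give the (E)-allylic alcohol.

Step 11
Reactants: 17 (2E,6E,10E)-2,6,10-trimethyltrideca-2,6,10-triene-1,13-diol
Product: 18 (3E,7E,11E)-13-bromo-4,8,12-trimethyltrideca-3,7,11-trien-1-ol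
Conditions: NBS, Me2S, CH2Cl2, −20 → 0 °C
Reagents that add atoms: N-bromosuccinimide, BrN1C(=O)CCC1=O
Why: Corey–Kim halogenation converts only the allylic alkoxysulfonium salt into the bromide, so the non-allylic primary hydroxyl should be returned on work-up.

Step 12
Reactants: 14 (2E,6E)-farnesyl phenyl sulfone; 18 (3E,7E,11E)-13-bromo-4,8,12-trimethyltrideca-3,7,11-trien-1-ol
Product: 20 (3E,7E,11E,14RS,15E,19E)-4,8,12,16,20,24-hexamethyl-14-(phenylsulfonyl)pentacosa-3,7,11,15,19,23-hexaen-1-ol, via lithiated sulfone 19 (not isolated)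
Conditions: 14 (2.2 equiv), n-BuLi (2.2 equiv), THF, −78 °C; then 18, −78 → −20 °C
Reagents that add atoms: none
Why: Biellmann-type alkylation, in which the α-sulfonyl allyl anion attacks the primary allylic bromide through its α-carbon (SN2) and joins the C15 and C16 pieces without moving a double bond, the second equivalent of anion buffering the free hydroxyl.

Step 13
Reactants: 20 (3E,7E,11E,14RS,15E,19E)-4,8,12,16,20,24-hexamethyl-14-(phenylsulfonyl)pentacosa-3,7,11,15,19,23-hexaen-1-ol
Product: 21 (3E,7E,11E,15E,19E)-4,8,12,16,20,24-hexamethylpentacosa-3,7,11,15,19,23-hexaen-1-ol (homohexaprenol)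
Conditions: PdCl2(dppp) (5 mol %), LiBHEt3 (4 equiv), THF, 0 °C
Reagents that add atoms: none
Why: Palladium-catalysed reductive desulfonylation of the allylic sulfone delivers hydride to the less substituted terminus of the π-allyl intermediate, so the C15=C16 double bond should stay in place and stay E.

Step 14
Reactants: 21 (3E,7E,11E,15E,19E)-4,8,12,16,20,24-hexamethylpentacosa-3,7,11,15,19,23-hexaen-1-ol
Product: 22 (3E,7E,11E,15E,19E)-1-bromo-4,8,12,16,20,24-hexamethylpentacosa-3,7,11,15,19,23-hexaene (homohexaprenyl bromide)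
Conditions: CBr4, PPh3, CH2Cl2, 0 °C
Reagents that add atoms: carbon tetrabromide, BrC(Br)(Br)Br
Why: Appel bromination of a primary alcohol under neutral conditions that leave the polyene alone.

Step 15
Reactants: 22 homohexaprenyl bromide; 12 (2R,6S,10E)-12-(1,4-dimethoxy-3-methylnaphthalen-2-yl)-6,10-dimethyldodec-10-en-2-yl 4-methylbenzenesulfonate
Product: 24 2-[(2E,7R,11S,14E,18E,22E,26E,30E)-3,7,11,15,19,23,27,31,35-nonamethylhexatriaconta-2,14,18,22,26,30,34-heptaen-1-yl]-1,4-dimethoxy-3-methylnaphthalene, via homohexaprenylmagnesium bromide 23 (not isolated)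
Conditions: 22 (1.5 equiv), Mg, THF, 35 °C; then 12, CuI (10 mol %), TMEDA (20 mol %), LiOMe (1 equiv), THF, 0 °C, 24 h
Reagents that add atoms: none
Why: Grignard reagent 23 transmetalates to copper to give a TMEDA/LiOMe-stabilised alkylcuprate, which attacks C11 of tosylate 12 from the side opposite the leaving group (SN2-type oxidative addition) and then forms the C11–C12 bond by reductive elimination. The closest known reaction type is the copper-catalysed cross-coupling of unactivated secondary alkyl tosylates with alkyl Grignard reagents, a Kumada-type sp3–sp3 coupling that runs with inversion. No ring is closed. The only new stereocentre, C11, is under substrate control: clean inversion of the 2R tosylate (from (R)-propylene oxide) should give 11S, while C7 and all double bonds are spectators. The step needs substitution to beat E2 elimination and radical racemisation, which the tosylate leaving group (not a halide), the TMEDA/LiOMe additives and 0 °C should secure; it also needs the nucleophile to react only through C12, which holds because C12 is homoallylic and no allyl transposition is possible. The quinone is masked as its dimethyl ether, so the Grignard reagent meets no electrophile other than C11.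

Step 16
Reactants: 24 2-[(2E,7R,11S,14E,18E,22E,26E,30E)-3,7,11,15,19,23,27,31,35-nonamethylhexatriaconta-2,14,18,22,26,30,34-heptaen-1-yl]-1,4-dimethoxy-3-methylnaphthalene
Product: 25 2-methyl-3-[(2E,7R,11S,14E,18E,22E,26E,30E)-3,7,11,15,19,23,27,31,35-nonamethylhexatriaconta-2,14,18,22,26,30,34-heptaen-1-yl]naphthalene-1,4-dione
Conditions: (NH4)2Ce(NO3)6 (2.5 equiv), MeCN/H2O/CH2Cl2, 0 °C
Reagents that add atoms: water, O
Why: Oxidative demethylation of the 1,4-dimethoxyarene through its radical cation should give the naphthoquinone, the isolated trisubstituted alkenes and both sp3 stereocentres being inert under these brief, cold conditions.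

Compound list
1 | (S)-citronellyl bromide, (6S)-8-bromo-2,6-dimethyloct-2-ene | BrCC[C@@H](C)CCC=C(C)C | starting material
2 | (R)-propylene oxide, (R)-2-methyloxirane | C[C@@H]1CO1 | starting material
3 | (S)-citronellylmagnesium bromide | Br[Mg]CC[C@@H](C)CCC=C(C)C | intermediate (not isolated)
4 | (2R,6R)-6,10-dimethylundec-9-en-2-ol | C[C@@H](O)CCC[C@@H](C)CCC=C(C)C | intermediate
5 | (4R,8R)-4-methylnonane-1,8-diol | C[C@@H](O)CCC[C@@H](C)CCCO | intermediate
6 | (2R,6R)-9-iodo-6-methylnonan-2-ol | C[C@@H](O)CCC[C@@H](C)CCCI | intermediate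
7 | (2R,6S)-6-methylundec-10-yn-2-ol | C[C@@H](O)CCC[C@@H](C)CCCC#C | intermediate
8 | 1,4-dimethoxy-2-methylnaphthalene | COc1c(C)cc(OC)c2ccccc12 | starting material
9 | 2-(chloromethyl)-1,4-dimethoxy-3-methylnaphthalene | COc1c(C)c(CCl)c(OC)c2ccccc12 | intermediate
10 | (E)-alkenylalane from 7, dimethylaluminium alkoxide of (2R,6S,10E)-11-(dimethylalumanyl)-6,10-dimethylundec-10-en-2-ol | C[C@@H](O[Al](C)C)CCC[C@@H](C)CCC/C(C)=C/[Al](C)C | intermediate (not isolated)
11 | (2R,6S,10E)-12-(1,4-dimethoxy-3-methylnaphthalen-2-yl)-6,10-dimethyldodec-10-en-2-ol | C[C@@H](O)CCC[C@@H](C)CCC/C(C)=C/Cc1c(C)c(OC)c2ccccc2c1OC | intermediate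
12 | (2R,6S,10E)-12-(1,4-dimethoxy-3-methylnaphthalen-2-yl)-6,10-dimethyldodec-10-en-2-yl 4-methylbenzenesulfonate | C[C@@H](OS(=O)(=O)c1ccc(C)cc1)CCC[C@@H](C)CCC/C(C)=C/Cc1c(C)c(OC)c2ccccc2c1OC | intermediate
13 | (2E,6E)-farnesyl bromide, (2E,6E)-1-bromo-3,7,11-trimethyldodeca-2,6,10-triene | BrC/C=C(\C)CC/C=C(\C)CCC=C(C)C | starting material
14 | (2E,6E)-farnesyl phenyl sulfone, {[(2E,6E)-3,7,11-trimethyldodeca-2,6,10-trien-1-yl]sulfonyl}benzene | O=S(=O)(C/C=C(\C)CC/C=C(\C)CCC=C(C)C)c1ccccc1 | intermediate
15 | isopropoxydimethyl[(3E,7E)-4,8,12-trimethyltrideca-3,7,11-trien-1-yl]silane | CC(C)O[Si](C)(C)CC/C=C(\C)CC/C=C(\C)CCC=C(C)C | intermediate (not isolated)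
16 | (3E,7E)-4,8,12-trimethyltrideca-3,7,11-trien-1-ol (homofarnesol) | OCC/C=C(\C)CC/C=C(\C)CCC=C(C)C | intermediate
17 | (2E,6E,10E)-2,6,10-trimethyltrideca-2,6,10-triene-1,13-diol | OCC/C=C(\C)CC/C=C(\C)CC/C=C(\C)CO | intermediate
18 | (3E,7E,11E)-13-bromo-4,8,12-trimethyltrideca-3,7,11-trien-1-ol | OCC/C=C(\C)CC/C=C(\C)CC/C=C(\C)CBr | intermediate
19 | 1-lithio-(2E,6E)-farnesyl phenyl sulfone | [Li]C(/C=C(\C)CC/C=C(\C)CCC=C(C)C)S(=O)(=O)c1ccccc1 | intermediate (not isolated)
20 | (3E,7E,11E,14RS,15E,19E)-4,8,12,16,20,24-hexamethyl-14-(phenylsulfonyl)pentacosa-3,7,11,15,19,23-hexaen-1-ol | OCC/C=C(\C)CC/C=C(\C)CC/C=C(\C)CC(/C=C(\C)CC/C=C(\C)CCC=C(C)C)S(=O)(=O)c1ccccc1 | intermediate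
21 | (3E,7E,11E,15E,19E)-4,8,12,16,20,24-hexamethylpentacosa-3,7,11,15,19,23-hexaen-1-ol (homohexaprenol) | OCC/C=C(\C)CC/C=C(\C)CC/C=C(\C)CC/C=C(\C)CC/C=C(\C)CCC=C(C)C | intermediate
22 | (3E,7E,11E,15E,19E)-1-bromo-4,8,12,16,20,24-hexamethylpentacosa-3,7,11,15,19,23-hexaene (homohexaprenyl bromide) | BrCC/C=C(\C)CC/C=C(\C)CC/C=C(\C)CC/C=C(\C)CC/C=C(\C)CCC=C(C)C | intermediate
23 | [(3E,7E,11E,15E,19E)-4,8,12,16,20,24-hexamethylpentacosa-3,7,11,15,19,23-hexaen-1-yl]magnesium bromide | Br[Mg]CC/C=C(\C)CC/C=C(\C)CC/C=C(\C)CC/C=C(\C)CC/C=C(\C)CCC=C(C)C | intermediate (not isolated)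
24 | 2-[(2E,7R,11S,14E,18E,22E,26E,30E)-3,7,11,15,19,23,27,31,35-nonamethylhexatriaconta-2,14,18,22,26,30,34-heptaen-1-yl]-1,4-dimethoxy-3-methylnaphthalene | CC(C)=CCC/C(C)=C/CC/C(C)=C/CC/C(C)=C/CC/C(C)=C/CC/C(C)=C/CC[C@@H](C)CCC[C@@H](C)CCC/C(C)=C/Cc1c(C)c(OC)c2ccccc2c1OC | intermediate
25 | 2-methyl-3-[(2E,7R,11S,14E,18E,22E,26E,30E)-3,7,11,15,19,23,27,31,35-nonamethylhexatriaconta-2,14,18,22,26,30,34-heptaen-1-yl]naphthalene-1,4-dione | CC(C)=CCC/C(C)=C/CC/C(C)=C/CC/C(C)=C/CC/C(C)=C/CC/C(C)=C/CC[C@@H](C)CCC[C@@H](C)CCC/C(C)=C/CC1=C(C)C(=O)c2ccccc2C1=O | target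

Total step count: 16.
Longest linear sequence: 8 steps (steps 1, 2, 3, 4, 6, 7, 15, 16; the farnesyl branch, steps 9 to 16, is equally long).

Steps most likely to fail

1. Step 15. The secondary tosylate may undergo E2 elimination faster than substitution, single-electron pathways at copper may erode the inversion at C11, and Wurtz homocoupling may consume the bromide while the Grignard reagent forms. The fallback sets out from 22 and 12 and comes back at 24; it replaces the organocopper coupling by the alkylation of a sulfone-stabilised carbanion. Bromide 22 with PhSO2Na (DMF, 60 °C) should give homohexaprenyl phenyl sulfone F1. Its lithio derivative (n-BuLi, THF/DMPU, −78 °C → rt) should displace the tosylate of 12 in a classical SN2 alkylation, again with inversion at C11, to give the C12-phenylsulfonyl coupling product F2 as a mixture of C12 epimers. Reductive desulfonylation (6% sodium amalgam, Na2HPO4, MeOH/THF, −20 °C) removes the auxiliary sulfone and returns to 24.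

2. Step 6. The aluminium alkoxide formed from the free hydroxyl may slow transmetalation of the alkenylalane to nickel, and protodealumination may outrun the coupling. The fallback sets out from 7 and 9 and comes back at 11; it reverses the roles of the partners and moves to a palladium/zinc coupling. The same carboalumination of 7, quenched with I2 (THF, −30 °C), should give the (E)-alkenyl iodide F3. Chloride 9 is converted (Zn dust, LiCl, THF, rt) into the benzylic zinc chloride F4. Negishi coupling of F3 with F4 (2.2 equiv, Pd(PPh3)4, THF, rt) then gives 11 with retention of the alkene geometry.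

3. Step 12. Proton transfer from the free hydroxyl may quench the carbanion, the resulting alkoxide may be O-alkylated by the allylic bromide, and the allyl anion may react in part through its γ-carbon. The fallback sets out from 18 and comes back at 20; it masks the hydroxyl so that the carbanion meets no acidic proton. Silylation of 18 (TBSCl, imidazole, DMF, rt) should give the silyl ether F5. Alkylation of 19 (1.1 equiv, THF, −78 → −20 °C) with F5 gives the silylated sulfone F6, and TBAF (THF, rt) frees 20.

Further compounds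
F1 | step 15 | {[(3E,7E,11E,15E,19E)-4,8,12,16,20,24-hexamethylpentacosa-3,7,11,15,19,23-hexaen-1-yl]sulfonyl}benzene (homohexaprenyl phenyl sulfone) | O=S(=O)(CC/C=C(\C)CC/C=C(\C)CC/C=C(\C)CC/C=C(\C)CC/C=C(\C)CCC=C(C)C)c1ccccc1
F2 | step 15 | 2-[(2E,7R,11S,12RS,14E,18E,22E,26E,30E)-3,7,11,15,19,23,27,31,35-nonamethyl-12-(phenylsulfonyl)hexatriaconta-2,14,18,22,26,30,34-heptaen-1-yl]-1,4-dimethoxy-3-methylnaphthalene | CC(C)=CCC/C(C)=C/CC/C(C)=C/CC/C(C)=C/CC/C(C)=C/CC/C(C)=C/CC(S(=O)(=O)c1ccccc1)[C@@H](C)CCC[C@@H](C)CCC/C(C)=C/Cc1c(C)c(OC)c2ccccc2c1OC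
F3 | step 6 | (2R,6S,10E)-11-iodo-6,10-dimethylundec-10-en-2-ol | C[C@@H](O)CCC[C@@H](C)CCC/C(C)=C/I
F4 | step 6 | [(1,4-dimethoxy-3-methylnaphthalen-2-yl)methyl]zinc chloride | COc1c(C)c(C[Zn]Cl)c(OC)c2ccccc12
F5 | step 12 | {[(3E,7E,11E)-13-bromo-4,8,12-trimethyltrideca-3,7,11-trien-1-yl]oxy}(tert-butyl)dimethylsilane | CC(C)(C)[Si](C)(C)OCC/C=C(\C)CC/C=C(\C)CC/C=C(\C)CBr
F6 | step 12 | tert-butyldimethylsilyl ether of 20, tert-butyl{[(3E,7E,11E,14RS,15E,19E)-4,8,12,16,20,24-hexamethyl-14-(phenylsulfonyl)pentacosa-3,7,11,15,19,23-hexaen-1-yl]oxy}dimethylsilane | CC(C)(C)[Si](C)(C)OCC/C=C(\C)CC/C=C(\C)CC/C=C(\C)CC(/C=C(\C)CC/C=C(\C)CCC=C(C)C)S(=O)(=O)c1ccccc1
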